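**Retrosynthetic overview**

- The target (2R,3R)-flavanonol is unmasked last from a protected 3-methoxyflavanone by debenzylation and removal of the O5 methyl group. O3 and O4 come from syn-dihydroxylation of the C3=C4 bond of an (S)-2-aryl-2H-chromene on the face anti to the C2 aryl group.
- Ring C is the only ring made: the C4–C4a bond is formed by gold-catalysed 6-endo-dig hydroarylation of an (S)-aryl propargyl ether that carries C3–C4 as a terminal alkyne.
- Feature used: C4a is one of two equivalent, strongly activated carbons ortho to the ether oxygen of a mirror-symmetric ring A (OMe/OBn/OMe at the future C5/C6/C7). No regiocontrol is needed, the C7 methyl ether is present from the start, and C5 is freed later through its peri relation to the C4 carbonyl.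
- The O1–C2 bond and the C2 stereocentre come from enantioconvergent copper-catalysed propargylic etherification of a racemic 1-arylpropargyl acetate (ring B aldehyde plus ethynylmagnesium bromide) with a phenol made by Dakin oxidation of O-benzylsyringaldehyde.
- Ring order: rings A and B are bought; ring C is closed in the key step.

Key step: step 7

Assumption: the (R,R) antipode of the Ph-pybox ligand is taken to give the (S)-configured ether in step 6; should a test reaction show the opposite sense, the (S,S) ligand is used and nothing else changes.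

**Route**

Step 1
Reactants: 1 3-hydroxy-4,5-dimethoxybenzaldehyde
Product: 2 3-(benzyloxy)-4,5-dimethoxybenzaldehyde
Conditions: BnBr, K2CO3, DMF, rt
Reagents that add atoms: benzyl bromide, BrCc1ccccc1
Why: Williamson etherification of the only phenol by SN2 on benzyl bromide; the aldehyde is inert to carbonate.

Step 2
Reactants: 2 3-(benzyloxy)-4,5-dimethoxybenzaldehyde; 3 ethynylmagnesium bromide
Product: 4 rac-1-[3-(benzyloxy)-4,5-dimethoxyphenyl]prop-2-yn-1-ol
Conditions: THF, 0 °C; then H2O, aq NH4Cl
Reagents that add atoms: ethynylmagnesium bromide (3), C#C[Mg]Br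
Why: Grignard 1,2-addition of the acetylide to the aryl aldehyde; the carbinol centre is made racemic on purpose, because step 6 passes through a planar intermediate and sets it afresh.

Step 3
Reactants: 4 rac-1-[3-(benzyloxy)-4,5-dimethoxyphenyl]prop-2-yn-1-ol
Product: 5 rac-1-[3-(benzyloxy)-4,5-dimethoxyphenyl]prop-2-yn-1-yl acetate
Conditions: Ac2O, Et3N, DMAP (cat.), CH2Cl2, 0 °C → rt
Reagents that add atoms: acetic anhydride, CC(=O)OC(C)=O
Why: DMAP-catalysed acylation of the secondary alcohol installs the leaving group needed for copper-catalysed propargylic substitution.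

Step 4
Reactants: 6 4-hydroxy-3,5-dimethoxybenzaldehyde (syringaldehyde)
Product: 7 4-(benzyloxy)-3,5-dimethoxybenzaldehyde
Conditions: BnBr, K2CO3, DMF, 60 °C
Reagents that add atoms: benzyl bromide, BrCc1ccccc1
Why: Williamson etherification of the acidic para-formyl phenol; gentle heating overcomes the two flanking methoxy groups.

Step 5
Reactants: 7 4-(benzyloxy)-3,5-dimethoxybenzaldehyde
Product: 9 4-(benzyloxy)-3,5-dimethoxyphenol, via aryl formate 8 (not isolated)
Conditions: mCPBA, CH2Cl2, 0 °C → rt; then K2CO3 (cat.), MeOH, rt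
Reagents that add atoms: 3-chloroperoxybenzoic acid, OOC(=O)c1cccc(Cl)c1
Why: Dakin-type Baeyer–Villiger oxidation, in which the electron-rich aryl group migrates to oxygen to give the formate, which methanolysis cleaves to the phenol.

Step 6
Reactants: 5 rac-1-[3-(benzyloxy)-4,5-dimethoxyphenyl]prop-2-yn-1-yl acetate; 9 4-(benzyloxy)-3,5-dimethoxyphenol
Product: 10 (S)-2-(benzyloxy)-5-{1-[3-(benzyloxy)-4,5-dimethoxyphenyl]prop-2-yn-1-yloxy}-1,3-dimethoxybenzene
Conditions: CuOTf·0.5C6H6 (5 mol%), (R,R)-Ph-pybox (10 mol%), iPr2NEt, CH2Cl2, −20 → 0 °C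
Reagents that add atoms: none
Why: Copper-catalysed asymmetric propargylic substitution (etherification with a phenol): the monovalent copper acetylide of 5 expels acetate to give a planar copper allenylidene, so both enantiomers of 5 converge, and the phenoxide of 9 adds through oxygen to the γ-carbon on the face left open by the pybox ligand, which sets C2 as (S); the para-blocked phenol and the amine base should favour O- over C-propargylation.

Step 7
Reactants: 10 (S)-2-(benzyloxy)-5-{1-[3-(benzyloxy)-4,5-dimethoxyphenyl]prop-2-yn-1-yloxy}-1,3-dimethoxybenzene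
Product: 11 (S)-6-(benzyloxy)-2-[3-(benzyloxy)-4,5-dimethoxyphenyl]-5,7-dimethoxy-2H-chromene
Conditions: Ph3PAuNTf2 (3 mol%), 4 Å MS, CH2Cl2, 0 °C → rt
Reagents that add atoms: none
Why: Cationic monovalent gold binds the terminal alkyne, the ring A carbon ortho to the ether oxygen (activated by one ortho and one para methoxy group) attacks the terminal alkyne carbon in an intramolecular Friedel–Crafts step, and rearomatisation followed by protodeauration of the vinyl-gold species releases the C3=C4 alkene and the catalyst. The closest known reaction type is the gold- or platinum-catalysed cycloisomerisation (alkyne hydroarylation) of aryl propargyl ethers to 2H-chromenes. Ring C closes in the 6-endo-dig mode, which terminal aryl propargyl ethers follow because the ortho carbon reaches the distal alkyne carbon through an unstrained six-membered transition state, whereas 5-exo attack at the internal carbon would need a bent O–C–C≡C array. No stereocentre is formed; C2, set in step 6, is not among the reacting atoms and should be carried through unchanged. The step needs regiocontrol on ring A and retention at C2: the mirror-symmetric OMe/OBn/OMe pattern makes the two ortho carbons equivalent, and a non-protic gold catalyst at low temperature should keep the benzylic, propargylic C–O bond from ionising.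

Step 8
Reactants: 11 (S)-6-(benzyloxy)-2-[3-(benzyloxy)-4,5-dimethoxyphenyl]-5,7-dimethoxy-2H-chromene
Product: 12 (2R,3S,4S)-6-(benzyloxy)-2-[3-(benzyloxy)-4,5-dimethoxyphenyl]-5,7-dimethoxychromane-3,4-diol
Conditions: OsO4 (2 mol%), NMO, acetone/H2O, 0 °C → rt
Reagents that add atoms: osmium tetroxide (catalytic oxygen carrier), O=[Os](=O)(=O)=O; N-methylmorpholine N-oxide, C[N+]1([O-])CCOCC1; water, O
Why: Catalytic OsO4/NMO syn-dihydroxylation, known for flav-3-enes, in which the osmium reagent adds to the C3=C4 bond from the face opposite the C2 aryl group and so sets C3 (S) and C4 (S) as the 2,3-trans-3,4-cis diol.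

Step 9
Reactants: 12 (2R,3S,4S)-6-(benzyloxy)-2-[3-(benzyloxy)-4,5-dimethoxyphenyl]-5,7-dimethoxychromane-3,4-diol
Product: 13 (2R,3R)-6-(benzyloxy)-2-[3-(benzyloxy)-4,5-dimethoxyphenyl]-3-hydroxy-5,7-dimethoxychroman-4-one
Conditions: activated MnO2 (excess), CH2Cl2, rt
Reagents that add atoms: none
Why: Chemoselective MnO2 oxidation of the benzylic C4 carbinol, activated by the ortho and para oxygens of ring A, while the non-benzylic C3 hydroxyl stays; the neutral heterogeneous oxidant leaves C2 and C3 untouched, and the reaction is stopped at full conversion to avoid glycol cleavage.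

Step 10
Reactants: 13 (2R,3R)-6-(benzyloxy)-2-[3-(benzyloxy)-4,5-dimethoxyphenyl]-3-hydroxy-5,7-dimethoxychroman-4-one
Product: 14 (2R,3R)-6-(benzyloxy)-2-[3-(benzyloxy)-4,5-dimethoxyphenyl]-3,5,7-trimethoxychroman-4-one
Conditions: Me3OBF4, 1,8-bis(dimethylamino)naphthalene, 4 Å MS, CH2Cl2, 0 °C → rt
Reagents that add atoms: trimethyloxonium tetrafluoroborate, C[O+](C)C.F[B-](F)(F)F
Why: O-methylation of the secondary alcohol by the oxonium salt, buffered by a hindered non-nucleophilic amine, so that no alkoxide or enolate forms and neither retro-oxa-Michael ring opening nor epimerisation at C3 is expected.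

Step 11
Reactants: 14 (2R,3R)-6-(benzyloxy)-2-[3-(benzyloxy)-4,5-dimethoxyphenyl]-3,5,7-trimethoxychroman-4-one
Product: 15 (2R,3R)-6-hydroxy-2-(3-hydroxy-4,5-dimethoxyphenyl)-3,5,7-trimethoxychroman-4-one
Conditions: H2 (1 atm), 10% Pd/C, EtOAc/MeOH, rt
Reagents that add atoms: none
Why: Hydrogenolysis of the two aryl benzyl ethers; at balloon pressure with monitoring, the flavanone C2–O1 bond and the aryl ketone should survive, as is usual for benzyl-protected dihydroflavonols.

Step 12
Reactants: 15 (2R,3R)-6-hydroxy-2-(3-hydroxy-4,5-dimethoxyphenyl)-3,5,7-trimethoxychroman-4-one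
Product: 16 (2R,3R)-5,6-dihydroxy-2-(3-hydroxy-4,5-dimethoxyphenyl)-3,7-dimethoxychroman-4-one (target)
Conditions: BCl3 (1 M in CH2Cl2, excess), CH2Cl2, −78 → 0 °C; then H2O
Reagents that add atoms: none
Why: Chelation-directed Lewis acid demethylation: boron held between the C4 carbonyl oxygen and O5 in a six-membered chelate exposes only the peri 5-O-methyl group to chloride attack at low temperature, while the C7, ring B and C3 methyl ethers lack this activation.

**Compound list**

1 | 3-hydroxy-4,5-dimethoxybenzaldehyde | COc1cc(C=O)cc(O)c1OC | starting material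
2 | 3-(benzyloxy)-4,5-dimethoxybenzaldehyde | COc1cc(C=O)cc(OCc2ccccc2)c1OC | intermediate
3 | ethynylmagnesium bromide | C#C[Mg]Br | starting material
4 | rac-1-[3-(benzyloxy)-4,5-dimethoxyphenyl]prop-2-yn-1-ol | C#CC(O)c1cc(OCc2ccccc2)c(OC)c(OC)c1 | intermediate
5 | rac-1-[3-(benzyloxy)-4,5-dimethoxyphenyl]prop-2-yn-1-yl acetate | C#CC(OC(C)=O)c1cc(OCc2ccccc2)c(OC)c(OC)c1 | intermediate
6 | 4-hydroxy-3,5-dimethoxybenzaldehyde (syringaldehyde) | COc1cc(C=O)cc(OC)c1O | starting material
7 | 4-(benzyloxy)-3,5-dimethoxybenzaldehyde | COc1cc(C=O)cc(OC)c1OCc1ccccc1 | intermediate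
8 | 4-(benzyloxy)-3,5-dimethoxyphenyl formate | COc1cc(OC=O)cc(OC)c1OCc1ccccc1 | intermediate
9 | 4-(benzyloxy)-3,5-dimethoxyphenol | COc1cc(O)cc(OC)c1OCc1ccccc1 | intermediate
10 | (S)-2-(benzyloxy)-5-{1-[3-(benzyloxy)-4,5-dimethoxyphenyl]prop-2-yn-1-yloxy}-1,3-dimethoxybenzene | C#C[C@@H](c1cc(OCc2ccccc2)c(OC)c(OC)c1)Oc1cc(OC)c(OCc2ccccc2)c(OC)c1 | intermediate
11 | (S)-6-(benzyloxy)-2-[3-(benzyloxy)-4,5-dimethoxyphenyl]-5,7-dimethoxy-2H-chromene | COc1cc2c(c(OC)c1OCc1ccccc1)C=C[C@@H](c1cc(OCc3ccccc3)c(OC)c(OC)c1)O2 | intermediate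
12 | (2R,3S,4S)-6-(benzyloxy)-2-[3-(benzyloxy)-4,5-dimethoxyphenyl]-5,7-dimethoxychromane-3,4-diol | COc1cc2c(c(OC)c1OCc1ccccc1)[C@H](O)[C@H](O)[C@@H](c1cc(OCc3ccccc3)c(OC)c(OC)c1)O2 | intermediate
13 | (2R,3R)-6-(benzyloxy)-2-[3-(benzyloxy)-4,5-dimethoxyphenyl]-3-hydroxy-5,7-dimethoxychroman-4-one | COc1cc2c(c(OC)c1OCc1ccccc1)C(=O)[C@H](O)[C@@H](c1cc(OCc3ccccc3)c(OC)c(OC)c1)O2 | intermediate
14 | (2R,3R)-6-(benzyloxy)-2-[3-(benzyloxy)-4,5-dimethoxyphenyl]-3,5,7-trimethoxychroman-4-one | COc1cc2c(c(OC)c1OCc1ccccc1)C(=O)[C@H](OC)[C@@H](c1cc(OCc3ccccc3)c(OC)c(OC)c1)O2 | intermediate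
15 | (2R,3R)-6-hydroxy-2-(3-hydroxy-4,5-dimethoxyphenyl)-3,5,7-trimethoxychroman-4-one | COc1cc2c(c(OC)c1O)C(=O)[C@H](OC)[C@@H](c1cc(O)c(OC)c(OC)c1)O2 | intermediate
16 | (2R,3R)-5,6-dihydroxy-2-(3-hydroxy-4,5-dimethoxyphenyl)-3,7-dimethoxychroman-4-one | COc1cc2c(c(O)c1O)C(=O)[C@H](OC)[C@@H](c1cc(O)c(OC)c(OC)c1)O2 | target

**Step count**

Total: 12 steps. Longest linear sequence: 10 steps (1 → 2 → 4 → 5 → 10 → 11 → 12 → 13 → 14 → 15 → 16; steps 1, 2, 3, 6, 7, 8, 9, 10, 11, 12).

**Steps most likely to fail, with fallbacks**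

Step 7 (key step). The cationic gold centre may act as a Lewis acid on the benzylic, propargylic C2–O bond, so that heterolysis erodes the configuration at C2 or cleaves the ether, and the electron-rich chromene may oligomerise on the catalyst. The fallback closes the same C4–C4a bond by Friedel–Crafts acylation instead of alkyne activation. It sets out from 10 and returns to the route at 13, replacing steps 7 to 9.
- Anti-Markovnikov hydroboration of the terminal alkyne of 10 (Cy2BH, THF, 0 °C; then NaBO3·4H2O) should give (S)-3-[4-(benzyloxy)-3,5-dimethoxyphenoxy]-3-[3-(benzyloxy)-4,5-dimethoxyphenyl]propanal F1.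
- Pinnick oxidation (NaClO2, NaH2PO4, 2-methyl-2-butene, tBuOH/H2O) should give (S)-3-[4-(benzyloxy)-3,5-dimethoxyphenoxy]-3-[3-(benzyloxy)-4,5-dimethoxyphenyl]propanoic acid F2. In this acid the C–O bond is no longer propargylic and lies β to a carboxyl group, so it should resist ionisation.
- (CF3CO)2O in CH2Cl2 at 0 °C forms the mixed anhydride, which acylates the activated ortho carbon of ring A to give (S)-6-(benzyloxy)-2-[3-(benzyloxy)-4,5-dimethoxyphenyl]-5,7-dimethoxychroman-4-one F3.
- Soft enolisation (TMSOTf, Et3N, CH2Cl2, 0 °C) gives (S)-6-(benzyloxy)-2-[3-(benzyloxy)-4,5-dimethoxyphenyl]-5,7-dimethoxy-4-(trimethylsilyloxy)-2H-chromene F4.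
- Rubottom oxidation with dimethyldioxirane in acetone at −20 °C, on the face anti to the C2 aryl group, followed by mild desilylation (citric acid, MeOH) should give 13.

Step 6. The copper allenylidene may be attacked by the very electron-rich ortho carbon of the phenol instead of its oxygen (C-propargylation), or the ligand may discriminate the two faces insufficiently. One recrystallisation of 12 or 13 is planned in any case to raise the enantiomeric purity. The fallback fixes the configuration by resolution and stereospecific substitution. It sets out from 4 and returns at 10.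
- Immobilised Candida antarctica lipase B with vinyl acetate in toluene at 30 °C should acylate the (R)-enantiomer (aryl as the large, ethynyl as the medium substituent) to give (R)-1-[3-(benzyloxy)-4,5-dimethoxyphenyl]prop-2-yn-1-yl acetate F5, which is separated from the unreacted (S)-alcohol.
- Methanolysis (K2CO3, MeOH, 0 °C) gives (R)-1-[3-(benzyloxy)-4,5-dimethoxyphenyl]prop-2-yn-1-ol F6.
- Mitsunobu reaction of this alcohol with phenol 9 (PPh3, DIAD, toluene, 0 °C) should proceed with inversion to give 10.

Step 10. While the α-hydroxy ketone is held in the alkylating medium it may open by retro-oxa-Michael loss of the ring A phenoxide or epimerise at C3 through the enol, and the hindered, hydrogen-bonded hydroxyl may alkylate incompletely. The fallback methylates O3 before the ketone exists. It sets out from 12 and returns at 14, replacing steps 9 and 10.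
- Bu2SnO in toluene at reflux with removal of water converts the cis-diol into the 2,2-dibutyl-1,3,2-dioxastannolane bridging O3 and O4 of 12 (stannylene acetal) F7.
- MeI and CsF in DMF at 40 °C should alkylate the equatorial, unhindered O3 to give (2R,3S,4S)-6-(benzyloxy)-2-[3-(benzyloxy)-4,5-dimethoxyphenyl]-3,5,7-trimethoxychroman-4-ol F8.
- Dess–Martin periodinane with NaHCO3 in CH2Cl2 oxidises the remaining C4 carbinol to give 14.

**Further compounds**

F1 | step 7 | (S)-3-[4-(benzyloxy)-3,5-dimethoxyphenoxy]-3-[3-(benzyloxy)-4,5-dimethoxyphenyl]propanal | O=CC[C@@H](c1cc(OCc2ccccc2)c(OC)c(OC)c1)Oc1cc(OC)c(OCc2ccccc2)c(OC)c1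
F2 | step 7 | (S)-3-[4-(benzyloxy)-3,5-dimethoxyphenoxy]-3-[3-(benzyloxy)-4,5-dimethoxyphenyl]propanoic acid | OC(=O)C[C@@H](c1cc(OCc2ccccc2)c(OC)c(OC)c1)Oc1cc(OC)c(OCc2ccccc2)c(OC)c1
F3 | step 7 | (S)-6-(benzyloxy)-2-[3-(benzyloxy)-4,5-dimethoxyphenyl]-5,7-dimethoxychroman-4-one | COc1cc2c(c(OC)c1OCc1ccccc1)C(=O)C[C@@H](c1cc(OCc3ccccc3)c(OC)c(OC)c1)O2
F4 | step 7 | (S)-6-(benzyloxy)-2-[3-(benzyloxy)-4,5-dimethoxyphenyl]-5,7-dimethoxy-4-(trimethylsilyloxy)-2H-chromene | COc1cc2c(c(OC)c1OCc1ccccc1)C(O[Si](C)(C)C)=C[C@@H](c1cc(OCc3ccccc3)c(OC)c(OC)c1)O2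
F5 | step 6 | (R)-1-[3-(benzyloxy)-4,5-dimethoxyphenyl]prop-2-yn-1-yl acetate | C#C[C@@H](OC(C)=O)c1cc(OCc2ccccc2)c(OC)c(OC)c1
F6 | step 6 | (R)-1-[3-(benzyloxy)-4,5-dimethoxyphenyl]prop-2-yn-1-ol | C#C[C@@H](O)c1cc(OCc2ccccc2)c(OC)c(OC)c1
F7 | step 10 | 2,2-dibutyl-1,3,2-dioxastannolane bridging O3 and O4 of 12 (stannylene acetal) | COc1cc2c(c(OC)c1OCc1ccccc1)[C@@H]1O[Sn](CCCC)(CCCC)O[C@@H]1[C@@H](c1cc(OCc3ccccc3)c(OC)c(OC)c1)O2
F8 | step 10 | (2R,3S,4S)-6-(benzyloxy)-2-[3-(benzyloxy)-4,5-dimethoxyphenyl]-3,5,7-trimethoxychroman-4-ol | COc1cc2c(c(OC)c1OCc1ccccc1)[C@H](O)[C@H](OC)[C@@H](c1cc(OCc3ccccc3)c(OC)c(OC)c1)O2
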